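**Plan**
Cuts: chromene O-1'–C-2' and C-3'=C-4' (asymmetric O-allylation, ring-closing metathesis); enone C-6–CH2 (coupling at an enol triflate) and C-5–CH2 (reductive alkylation of a 1,3-dione); C-5–C-6 (Claisen condensation); C-3a–C-7a of the cyclopentane (ring contraction).
Forward: the quaternary carbon C-7a is set on a cyclohexanone, the derived cyclohexene is contracted to the cyclopentane, the dione ring is closed, both side chains are added and the chromene is built last.
Enabling feature: ketone carbon C-4 sits on quaternary C-3a, next to quaternary C-7a, inside cyclopentane C-1/C-2/C-3/C-3a/C-7a. This is the product pattern of a 1,2-shift of a ring bond in a 1,2-dimethylcyclohexene whose CH2CO2H arm (future C-7/C-6) delivers the oxygen that becomes the C-4 carbonyl oxygen.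
Stereochemistry: C-7a from a chiral palladium catalyst (step 2); C-3a relayed from C-7a in step 7 (tethered syn delivery of oxygen, anti iodane, invertive shift, hence trans methyl groups and trans ring fusion); chromene C-2' from a second chiral palladium catalyst (step 18), independent of the core.

Key step: step 7

Assumption: locants of the bicyclic core follow indene numbering (C-4 ketone, C-3a and C-7a ring fusion); the sense of induction in steps 2 and 18 is assigned by analogy with the parent reactions of these ligand classes, and the mirror-image ligand is taken if the opposite sense is found.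

Step 1
Reactants: 1 2,6-dimethylcyclohexan-1-one
Product: 2 2,6-dimethylcyclohex-1-en-1-yl prop-2-en-1-yl carbonate
Conditions: LiN(SiMe3)2, THF, −78 °C; allyl chloroformate, TMEDA, −78 to 0 °C
Reagents that add atoms: allyl chloroformate, C=CCOC(=O)Cl
Why: The symmetrical ketone has only one enolate, the tetrasubstituted one, and hard lithium enolates of this kind should be acylated on oxygen by a chloroformate (enolate O-acylation).

Step 2
Reactants: 2 2,6-dimethylcyclohex-1-en-1-yl prop-2-en-1-yl carbonate
Product: 3 (2R)-2,6-dimethyl-2-(prop-2-en-1-yl)cyclohexan-1-one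
Conditions: Pd2(dba)3 (cat.), (R)-4-tert-butyl-2-[2-(diphenylphosphanyl)phenyl]-4,5-dihydro-1,3-oxazole (cat.), THF, 25 °C
Reagents that add atoms: none
Why: Zerovalent palladium ionises the allyl carbonate, CO2 is lost and the enolate recombines with the π-allyl complex inside the chiral P,N-ligand sphere (decarboxylative asymmetric Tsuji–Trost allylation), which should set quaternary C-2 as (R); the C-6 methine remains a mixture that is erased in step 3.

Step 3
Reactants: 3 (2R)-2,6-dimethyl-2-(prop-2-en-1-yl)cyclohexan-1-one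
Product: 4 (6R)-2,6-dimethyl-6-(prop-2-en-1-yl)cyclohex-1-en-1-yl trifluoromethanesulfonate
Conditions: KN(SiMe3)2, THF, −78 to 0 °C; PhNTf2
Reagents that add atoms: N-phenylbis(trifluoromethanesulfonimide), O=S(=O)(N(c1ccccc1)S(=O)(=O)C(F)(F)F)C(F)(F)F
Why: The ketone has a single α-hydrogen, so deprotonation and O-triflation can only give the tetrasubstituted enol triflate (enolate trapping).

Step 4
Reactants: 4 (6R)-2,6-dimethyl-6-(prop-2-en-1-yl)cyclohex-1-en-1-yl trifluoromethanesulfonate
Product: 5 (3R)-1,2,3-trimethyl-3-(prop-2-en-1-yl)cyclohex-1-ene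
Conditions: MeZnCl, Pd(PPh3)4 (cat.), THF, 60 °C
Reagents that add atoms: methylzinc chloride, C[Zn]Cl
Why: Oxidative addition of the enol triflate to zerovalent palladium, transmetalation from zinc and reductive elimination (Negishi coupling) should install the second vinylic methyl group without touching the terminal alkene or the stereocentre.

Step 5
Reactants: 5 (3R)-1,2,3-trimethyl-3-(prop-2-en-1-yl)cyclohex-1-ene
Product: 6 2-[(1R)-1,2,3-trimethylcyclohex-2-en-1-yl]acetaldehyde
Conditions: OsO4 (cat.), NaIO4, 2,6-lutidine, 1,4-dioxane/H2O, 25 °C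
Reagents that add atoms: sodium periodate, [Na+].[O-]I(=O)(=O)=O (oxygen passed on through catalytic OsO4)
Why: Osmylation should be much faster at the unhindered monosubstituted alkene than at the tetrasubstituted ring alkene, so dihydroxylation and periodate cleavage (Lemieux–Johnson oxidation) shorten the allyl group to the acetaldehyde arm chemoselectively.

Step 6
Reactants: 6 2-[(1R)-1,2,3-trimethylcyclohex-2-en-1-yl]acetaldehyde
Product: 7 2-[(1R)-1,2,3-trimethylcyclohex-2-en-1-yl]acetic acid
Conditions: NaClO2, NaH2PO4, 2-methylbut-2-ene, t-BuOH/H2O, 25 °C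
Reagents that add atoms: sodium chlorite, [Na+].[O-]Cl=O
Why: Buffered chlorite oxidises the aldehyde to the acid while the alkene scavenger removes HOCl before it can add to the ring alkene (Pinnick oxidation).

Step 7
Reactants: 7 2-[(1R)-1,2,3-trimethylcyclohex-2-en-1-yl]acetic acid
Product: 9 methyl 2-[(1R,2S)-2-acetyl-1,2-dimethylcyclopentyl]acetate, via acyloxycarbenium tosylate 8 (not isolated)
Conditions: PhI(OH)OTs, CH2Cl2/(CF3)2CHOH, −40 to 0 °C; then MeOH, 25 °C
Reagents that add atoms: methanol, CO
Why: Proposed new method: the ring alkene attacks electrophilic trivalent iodine, the tethered carboxyl group adds from its own face (5-exo-trig lactonisation, or 6-endo) and leaves the phenyl-λ3-iodanyl group anti on the other alkene carbon; reductive loss of iodobenzene is then accompanied by a 1,2-shift of the antiperiplanar ring C–C bond through a three-centre transition state, which contracts the cyclohexane to the cyclopentane and gives the acyloxycarbenium ion 8 that methanol opens to the keto ester. The closest known reaction types are the oxidative ring contraction of cyclohexenes by trivalent iodine or trivalent thallium in methanol or acetic acid and the oxylactonisation of alkenoic acids by PhI(OH)OTs. The new quaternary stereocentre is controlled by the resident one: oxygen delivery is intramolecular and therefore syn to the CH2CO2H arm, iodine is anti to it, and the shifting carbon enters with inversion on the arm face while keeping its own configuration, so the acetyl group should end trans to the arm and the two methyl groups trans to each other. Because both alkene carbons carry a methyl group, either regiochemistry of the lactonisation leads to the same product, so no regioselectivity is needed. The selectivity that is needed is shift of the ring bond in preference to methyl shift, proton loss or oxygen participation: the methyl group on the oxygen-bearing carbon is cis to iodine and cannot align, the lactone oxygen is a poor neighbouring group and a dioxolenium ion would place its cationic carbon at a bridgehead, so only the ring bond is antiperiplanar to the departing iodane in the conformer with equatorial iodine.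

Step 8
Reactants: 9 methyl 2-[(1R,2S)-2-acetyl-1,2-dimethylcyclopentyl]acetate
Product: 10 (3aS,7aR)-3a,7a-dimethyl-2,3,3a,7a-tetrahydro-1H-indene-4,6(5H,7H)-dione
Conditions: KOtBu, THF, 0 to 25 °C; aq. HCl
Reagents that add atoms: none
Why: The methyl ketone is enolised on its only α-carbon and the enolate attacks the ester in a 6-exo-trig Claisen (Dieckmann-type) condensation driven by deprotonation of the 1,3-dione; the trans arms on the cyclopentane give the trans ring fusion with no change at the quaternary centres.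

Step 9
Reactants: 11 methyl 2-hydroxy-2-methylpropanoate
Product: 12 methyl 2-methyl-2-[(triethylsilyl)oxy]propanoate
Conditions: Et3SiOTf, 2,6-lutidine, CH2Cl2, 0 °C
Reagents that add atoms: triethylsilyl trifluoromethanesulfonate, CC[Si](CC)(CC)OS(=O)(=O)C(F)(F)F
Why: The hindered tertiary alcohol should be silylated by the silyl triflate in the presence of a non-nucleophilic base (silyl ether formation).

Step 10
Reactants: 12 methyl 2-methyl-2-[(triethylsilyl)oxy]propanoate
Product: 13 2-methyl-2-[(triethylsilyl)oxy]propanal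
Conditions: i-Bu2AlH, CH2Cl2, −78 °C; aq. potassium sodium tartrate
Reagents that add atoms: none
Why: At low temperature the aluminium hemiacetal of the ester persists until work-up, so reduction should stop at the aldehyde (partial ester reduction).

Step 11
Reactants: 10 (3aS,7aR)-3a,7a-dimethyl-2,3,3a,7a-tetrahydro-1H-indene-4,6(5H,7H)-dione; 13 2-methyl-2-[(triethylsilyl)oxy]propanal
Product: 14 (3aS,7aR)-3a,7a-dimethyl-5-{2-methyl-2-[(triethylsilyl)oxy]propyl}-2,3,3a,7a-tetrahydro-1H-indene-4,6(5H,7H)-dione
Conditions: diethyl 2,6-dimethyl-1,4-dihydropyridine-3,5-dicarboxylate, L-proline (cat.), CH2Cl2, 25 °C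
Reagents that add atoms: none
Why: Amine-catalysed Knoevenagel condensation gives an alkylidene dione that is reduced in the same flask by hydride transfer from the dihydropyridine (three-component reductive alkylation), which should place the protected side chain on C-5 by C-alkylation only.

Step 12
Reactants: 14 (3aS,7aR)-3a,7a-dimethyl-5-{2-methyl-2-[(triethylsilyl)oxy]propyl}-2,3,3a,7a-tetrahydro-1H-indene-4,6(5H,7H)-dione
Product: 15 (3aS,7aR)-3a,7a-dimethyl-5-{2-methyl-2-[(triethylsilyl)oxy]propyl}-4-oxo-2,3,3a,4,7,7a-hexahydro-1H-inden-6-yl trifluoromethanesulfonate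
Conditions: Tf2O, Et3N, CH2Cl2, −78 °C
Reagents that add atoms: trifluoromethanesulfonic anhydride, O=S(=O)(OS(=O)(=O)C(F)(F)F)C(F)(F)F
Why: Sulfonylation of the enolised dione should take place on the oxygen at C-6, because the oxygen at C-4 is shielded by the neighbouring quaternary C-3a, which leaves the ketone where the target has it (enol triflate formation).

Step 13
Reactants: 15 (3aS,7aR)-3a,7a-dimethyl-5-{2-methyl-2-[(triethylsilyl)oxy]propyl}-4-oxo-2,3,3a,4,7,7a-hexahydro-1H-inden-6-yl trifluoromethanesulfonate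
Product: 16 (3aS,7aR)-3a,7a-dimethyl-5-{2-methyl-2-[(triethylsilyl)oxy]propyl}-6-(prop-2-en-1-yl)-1,2,3,3a,7,7a-hexahydro-4H-inden-4-one
Conditions: allylSnBu3, Pd(PPh3)4 (cat.), LiCl, THF, 65 °C
Reagents that add atoms: allyltributylstannane, C=CC[Sn](CCCC)(CCCC)CCCC
Why: The electron-poor vinyl triflate should add readily to zerovalent palladium and take the allyl group from tin (Stille coupling), giving the tetrasubstituted enone.

Step 14
Reactants: 16 (3aS,7aR)-3a,7a-dimethyl-5-{2-methyl-2-[(triethylsilyl)oxy]propyl}-6-(prop-2-en-1-yl)-1,2,3,3a,7,7a-hexahydro-4H-inden-4-one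
Product: 17 (3aS,7aR)-3a,7a-dimethyl-5-{2-methyl-2-[(triethylsilyl)oxy]propyl}-6-(2-oxopropyl)-1,2,3,3a,7,7a-hexahydro-4H-inden-4-one
Conditions: PdCl2 (cat.), CuCl, O2 (1 atm), DMF/H2O, 25 °C
Reagents that add atoms: water, O
Why: Markovnikov hydroxypalladation of the terminal alkene and β-hydride loss (Tsuji–Wacker oxidation) should give the methyl ketone, the tetrasubstituted enone alkene being inert.

Step 15
Reactants: 17 (3aS,7aR)-3a,7a-dimethyl-5-{2-methyl-2-[(triethylsilyl)oxy]propyl}-6-(2-oxopropyl)-1,2,3,3a,7,7a-hexahydro-4H-inden-4-one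
Product: 19 methyl 2-methyl-1-[(3aS,7aR)-3a,7a-dimethyl-5-{2-methyl-2-[(triethylsilyl)oxy]propyl}-4-oxo-2,3,3a,4,7,7a-hexahydro-1H-inden-6-yl]but-3-en-2-yl carbonate, via bromomagnesium alkoxide 18 (not isolated)
Conditions: CH2=CHMgBr, LaCl3·2LiCl, THF, −78 °C; then ClCO2Me, −78 to 0 °C
Reagents that add atoms: vinylmagnesium bromide, C=C[Mg]Br; methyl chloroformate, COC(=O)Cl
Why: Lanthanum-assisted 1,2-addition suppresses enolisation of the acidic methylene ketone, the unhindered methyl ketone reacts in preference to the neopentyl enone carbonyl, and the tertiary alkoxide is acylated in the same flask (Grignard addition, O-acylation); the carbinol configuration is irrelevant because this carbon is ionised in step 18.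

Step 16
Reactants: 20 4-methoxy-2-methylphenol
Product: 21 2-hydroxy-5-methoxy-3-methylbenzaldehyde
Conditions: MgCl2, Et3N, (CH2O)n, MeCN, reflux
Reagents that add atoms: paraformaldehyde (formaldehyde unit), C=O
Why: The magnesium phenoxide directs formaldehyde to the only free ortho position and a second formaldehyde accepts hydride (Casnati–Skattebøl ortho-formylation).

Step 17
Reactants: 21 2-hydroxy-5-methoxy-3-methylbenzaldehyde
Product: 22 2-ethenyl-4-methoxy-6-methylphenol
Conditions: Ph3PCH3Br, KOtBu (excess), THF, 0 to 25 °C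
Reagents that add atoms: methyltriphenylphosphonium bromide, C[P+](c1ccccc1)(c1ccccc1)c1ccccc1.[Br-]
Why: Excess ylide first forms the phenoxide and then methylenates the aldehyde (Wittig reaction).

Step 18
Reactants: 19 methyl 2-methyl-1-[(3aS,7aR)-3a,7a-dimethyl-5-{2-methyl-2-[(triethylsilyl)oxy]propyl}-4-oxo-2,3,3a,4,7,7a-hexahydro-1H-inden-6-yl]but-3-en-2-yl carbonate; 22 2-ethenyl-4-methoxy-6-methylphenol
Product: 23 (3aS,7aR)-6-[(2R)-2-(2-ethenyl-4-methoxy-6-methylphenoxy)-2-methylbut-3-en-1-yl]-3a,7a-dimethyl-5-{2-methyl-2-[(triethylsilyl)oxy]propyl}-1,2,3,3a,7,7a-hexahydro-4H-inden-4-one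
Conditions: Pd2(dba)3·CHCl3 (cat.), (R,R)-N,N'-(cyclohexane-1,2-diyl)bis[2-(diphenylphosphanyl)benzamide] (cat.), CH2Cl2, 25 °C
Reagents that add atoms: none
Why: Zerovalent palladium ionises both carbinol epimers to π-allyl complexes that interconvert through the η1 form at the CH2 terminus, and the phenol attacks the more substituted terminus inside the chiral pocket (asymmetric Tsuji–Trost O-allylation run as a dynamic kinetic asymmetric transformation), which should give the (R)-configured tertiary aryl ether under catalyst control, independent of the remote stereocentres.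

Step 19
Reactants: 23 (3aS,7aR)-6-[(2R)-2-(2-ethenyl-4-methoxy-6-methylphenoxy)-2-methylbut-3-en-1-yl]-3a,7a-dimethyl-5-{2-methyl-2-[(triethylsilyl)oxy]propyl}-1,2,3,3a,7,7a-hexahydro-4H-inden-4-one
Product: 24 (3aS,7aR)-6-{[(2R)-6-methoxy-2,8-dimethyl-2H-chromen-2-yl]methyl}-3a,7a-dimethyl-5-{2-methyl-2-[(triethylsilyl)oxy]propyl}-1,2,3,3a,7,7a-hexahydro-4H-inden-4-one
Conditions: second-generation Grubbs catalyst (H2IMes)(PCy3)Cl2Ru=CHPh (cat.), CH2Cl2, 40 °C
Reagents that add atoms: none
Why: The two terminal vinyl groups should be joined by ring-closing metathesis with loss of ethene to give the six-membered chromene ring, the ether stereocentre and the tetrasubstituted enone taking no part.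

Step 20
Reactants: 24 (3aS,7aR)-6-{[(2R)-6-methoxy-2,8-dimethyl-2H-chromen-2-yl]methyl}-3a,7a-dimethyl-5-{2-methyl-2-[(triethylsilyl)oxy]propyl}-1,2,3,3a,7,7a-hexahydro-4H-inden-4-one
Product: 25 (3aS,7aR)-5-(2-hydroxy-2-methylpropyl)-6-{[(2R)-6-methoxy-2,8-dimethyl-2H-chromen-2-yl]methyl}-3a,7a-dimethyl-1,2,3,3a,7,7a-hexahydro-4H-inden-4-one
Conditions: HF·pyridine, pyridine, THF, 0 °C
Reagents that add atoms: none
Why: Buffered fluoride should cleave the Si–O bond of the tertiary silyl ether under conditions mild enough for the allylic aryl ether and the enone (desilylation).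

**Compound list**
1 | 2,6-dimethylcyclohexan-1-one (cis/trans mixture) | CC1CCCC(C)C1=O | starting material
2 | 2,6-dimethylcyclohex-1-en-1-yl prop-2-en-1-yl carbonate (racemic) | C=CCOC(=O)OC1=C(C)CCCC1C | intermediate
3 | (2R)-2,6-dimethyl-2-(prop-2-en-1-yl)cyclohexan-1-one (both C-6 epimers) | O=C1C(C)CCC[C@]1(C)CC=C | intermediate
4 | (6R)-2,6-dimethyl-6-(prop-2-en-1-yl)cyclohex-1-en-1-yl trifluoromethanesulfonate | FC(F)(F)S(=O)(=O)OC1=C(C)CCC[C@]1(C)CC=C | intermediate
5 | (3R)-1,2,3-trimethyl-3-(prop-2-en-1-yl)cyclohex-1-ene | CC1=C(C)CCC[C@]1(C)CC=C | intermediate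
6 | 2-[(1R)-1,2,3-trimethylcyclohex-2-en-1-yl]acetaldehyde | CC1=C(C)CCC[C@]1(C)CC=O | intermediate
7 | 2-[(1R)-1,2,3-trimethylcyclohex-2-en-1-yl]acetic acid | CC1=C(C)CCC[C@]1(C)CC(=O)O | intermediate
8 | (4aR,7aS)-1,4a,7a-trimethyl-3-oxo-4,4a,5,6,7,7a-hexahydro-3H-cyclopenta[c]pyran-2-ium 4-methylbenzenesulfonate (trans-fused cyclic acyloxycarbenium ion) | C[C@]12CCC[C@]1(C)CC(=O)[O+]=C2C.[O-]S(=O)(=O)c1ccc(C)cc1 | intermediate (not isolated)
9 | methyl 2-[(1R,2S)-2-acetyl-1,2-dimethylcyclopentyl]acetate (methyl groups trans) | CC(=O)[C@@]1(C)CCC[C@]1(C)CC(=O)OC | intermediate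
10 | (3aS,7aR)-3a,7a-dimethyl-2,3,3a,7a-tetrahydro-1H-indene-4,6(5H,7H)-dione (trans-fused; largely enolised) | O=C1CC(=O)[C@@]2(C)CCC[C@]2(C)C1 | intermediate
11 | methyl 2-hydroxy-2-methylpropanoate | COC(=O)C(C)(C)O | starting material
12 | methyl 2-methyl-2-[(triethylsilyl)oxy]propanoate | COC(=O)C(C)(C)O[Si](CC)(CC)CC | intermediate
13 | 2-methyl-2-[(triethylsilyl)oxy]propanal | O=CC(C)(C)O[Si](CC)(CC)CC | intermediate
14 | (3aS,7aR)-3a,7a-dimethyl-5-{2-methyl-2-[(triethylsilyl)oxy]propyl}-2,3,3a,7a-tetrahydro-1H-indene-4,6(5H,7H)-dione (diketo form drawn; C-5 not defined) | O=C1C(CC(C)(C)O[Si](CC)(CC)CC)C(=O)[C@@]2(C)CCC[C@]2(C)C1 | intermediate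
15 | (3aS,7aR)-3a,7a-dimethyl-5-{2-methyl-2-[(triethylsilyl)oxy]propyl}-4-oxo-2,3,3a,4,7,7a-hexahydro-1H-inden-6-yl trifluoromethanesulfonate | FC(F)(F)S(=O)(=O)OC1=C(CC(C)(C)O[Si](CC)(CC)CC)C(=O)[C@@]2(C)CCC[C@]2(C)C1 | intermediate
16 | (3aS,7aR)-3a,7a-dimethyl-5-{2-methyl-2-[(triethylsilyl)oxy]propyl}-6-(prop-2-en-1-yl)-1,2,3,3a,7,7a-hexahydro-4H-inden-4-one | C=CCC1=C(CC(C)(C)O[Si](CC)(CC)CC)C(=O)[C@@]2(C)CCC[C@]2(C)C1 | intermediate
17 | (3aS,7aR)-3a,7a-dimethyl-5-{2-methyl-2-[(triethylsilyl)oxy]propyl}-6-(2-oxopropyl)-1,2,3,3a,7,7a-hexahydro-4H-inden-4-one | CC(=O)CC1=C(CC(C)(C)O[Si](CC)(CC)CC)C(=O)[C@@]2(C)CCC[C@]2(C)C1 | intermediate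
18 | bromomagnesium 2-methyl-1-[(3aS,7aR)-3a,7a-dimethyl-5-{2-methyl-2-[(triethylsilyl)oxy]propyl}-4-oxo-2,3,3a,4,7,7a-hexahydro-1H-inden-6-yl]but-3-en-2-olate (both carbinol epimers) | C=CC(C)(O[Mg]Br)CC1=C(CC(C)(C)O[Si](CC)(CC)CC)C(=O)[C@@]2(C)CCC[C@]2(C)C1 | intermediate (not isolated)
19 | methyl 2-methyl-1-[(3aS,7aR)-3a,7a-dimethyl-5-{2-methyl-2-[(triethylsilyl)oxy]propyl}-4-oxo-2,3,3a,4,7,7a-hexahydro-1H-inden-6-yl]but-3-en-2-yl carbonate (both carbinol epimers) | C=CC(C)(OC(=O)OC)CC1=C(CC(C)(C)O[Si](CC)(CC)CC)C(=O)[C@@]2(C)CCC[C@]2(C)C1 | intermediate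
20 | 4-methoxy-2-methylphenol | COc1ccc(O)c(C)c1 | starting material
21 | 2-hydroxy-5-methoxy-3-methylbenzaldehyde | COc1cc(C)c(O)c(C=O)c1 | intermediate
22 | 2-ethenyl-4-methoxy-6-methylphenol | COc1cc(C)c(O)c(C=C)c1 | intermediate
23 | (3aS,7aR)-6-[(2R)-2-(2-ethenyl-4-methoxy-6-methylphenoxy)-2-methylbut-3-en-1-yl]-3a,7a-dimethyl-5-{2-methyl-2-[(triethylsilyl)oxy]propyl}-1,2,3,3a,7,7a-hexahydro-4H-inden-4-one | C=C[C@@](C)(CC1=C(CC(C)(C)O[Si](CC)(CC)CC)C(=O)[C@@]2(C)CCC[C@]2(C)C1)Oc1c(C)cc(OC)cc1C=C | intermediate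
24 | (3aS,7aR)-6-{[(2R)-6-methoxy-2,8-dimethyl-2H-chromen-2-yl]methyl}-3a,7a-dimethyl-5-{2-methyl-2-[(triethylsilyl)oxy]propyl}-1,2,3,3a,7,7a-hexahydro-4H-inden-4-one | COc1cc(C)c2c(c1)C=C[C@@](C)(CC1=C(CC(C)(C)O[Si](CC)(CC)CC)C(=O)[C@@]3(C)CCC[C@]3(C)C1)O2 | intermediate
25 | (3aS,7aR)-5-(2-hydroxy-2-methylpropyl)-6-{[(2R)-6-methoxy-2,8-dimethyl-2H-chromen-2-yl]methyl}-3a,7a-dimethyl-1,2,3,3a,7,7a-hexahydro-4H-inden-4-one | COc1cc(C)c2c(c1)C=C[C@@](C)(CC1=C(CC(C)(C)O)C(=O)[C@@]3(C)CCC[C@]3(C)C1)O2 | target

Total step count: 20.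
Longest linear sequence: 16 steps (steps 1–8, 11–15, 18–20, from 2,6-dimethylcyclohexanone).

**Steps most likely to fail**

Step 7 (Proposed new method). The tertiary alkyl-λ3-iodane may lose a proton to give an allylic lactone faster than the ring bond shifts, because the lactone oxygen is only a weak electron donor; acid-catalysed hydrolactonisation of unreacted alkene acid by the sulfonic acid formed is a second drain. The fallback uses the ether-assisted variant, the reaction type established for oxidative ring contraction of cyclohexenes in methanol. It sets out from aldehyde 6, which is reduced with NaBH4 in MeOH to 2-[(1R)-1,2,3-trimethylcyclohex-2-en-1-yl]ethan-1-ol F1. Treatment of F1 with PhI(OH)OTs in MeOH at 0 °C should add the hydroxyl group syn to its arm and the iodane anti, and the strongly donating ether oxygen then drives the same invertive ring contraction; methanol captures the cyclic oxocarbenium ion as (4aR,7aS)-1-methoxy-1,4a,7a-trimethyloctahydrocyclopenta[c]pyran F2. CrO3/H2SO4 in acetone hydrolyses the ketal and oxidises the liberated primary alcohol to 2-[(1R,2S)-2-acetyl-1,2-dimethylcyclopentyl]acetic acid F3, and Me3SiCHN2 in MeOH/toluene gives the methyl ester, so the route is rejoined at 9.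

Step 18. Attack of the ortho,ortho'-disubstituted phenol on the tertiary terminus may be slow, so that β-hydride loss from the π-allyl complex (diene formation) or attack at the CH2 terminus takes over, and facial discrimination between methyl and CH2R may be incomplete. The fallback gives up catalyst control and builds the chromene by condensation. It sets out from methyl ketone 17: vinyl addition as in step 15 but with aqueous quench gives (3aS,7aR)-6-(2-hydroxy-2-methylbut-3-en-1-yl)-3a,7a-dimethyl-5-{2-methyl-2-[(triethylsilyl)oxy]propyl}-1,2,3,3a,7,7a-hexahydro-4H-inden-4-one F4. Pyridinium chlorochromate [C5H5NH][CrO3Cl] in CH2Cl2 effects the oxidative 1,3-transposition (Babler–Dauben oxidation) to 3-methyl-4-[(3aS,7aR)-3a,7a-dimethyl-5-{2-methyl-2-[(triethylsilyl)oxy]propyl}-4-oxo-2,3,3a,4,7,7a-hexahydro-1H-inden-6-yl]but-2-enal F5. Heating F5 with phenol 20, PhB(OH)2 and AcOH in toluene should give the chromene by ortho-alkenylation and oxa-6π electrocyclisation as both C-2' epimers, which are separated by preparative chromatography on a chiral stationary phase; the route is rejoined at 24.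

Step 11. Knoevenagel condensation with the α-quaternary aldehyde may be too slow, so that the dione is consumed by self-condensation or the aldehyde by hydride transfer before the alkylidene dione forms. The fallback installs the side chain by allylation and hydration. It sets out from dione 10: Pd(PPh3)4 and 2-methylallyl methyl carbonate in THF (Tsuji–Trost C-allylation) should give (3aS,7aR)-3a,7a-dimethyl-5-(2-methylprop-2-en-1-yl)-2,3,3a,7a-tetrahydro-1H-indene-4,6(5H,7H)-dione F6. Co(acac)2, PhSiH3 and O2 in i-PrOH (Mukaiyama hydration) convert the 1,1-disubstituted alkene into (3aS,7aR)-5-(2-hydroxy-2-methylpropyl)-3a,7a-dimethyl-2,3,3a,7a-tetrahydro-1H-indene-4,6(5H,7H)-dione F7. Et3SiOTf/2,6-lutidine followed by mild aqueous cleavage of the enol silyl ether rejoins the route at 14.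

**Further compounds**
F1 | step 7 | 2-[(1R)-1,2,3-trimethylcyclohex-2-en-1-yl]ethan-1-ol | CC1=C(C)CCC[C@]1(C)CCO
F2 | step 7 | (4aR,7aS)-1-methoxy-1,4a,7a-trimethyloctahydrocyclopenta[c]pyran (C-1 epimers) | C[C@]12CCC[C@]1(C)CCOC2(C)OC
F3 | step 7 | 2-[(1R,2S)-2-acetyl-1,2-dimethylcyclopentyl]acetic acid | CC(=O)[C@@]1(C)CCC[C@]1(C)CC(=O)O
F4 | step 18 | (3aS,7aR)-6-(2-hydroxy-2-methylbut-3-en-1-yl)-3a,7a-dimethyl-5-{2-methyl-2-[(triethylsilyl)oxy]propyl}-1,2,3,3a,7,7a-hexahydro-4H-inden-4-one (both carbinol epimers) | C=CC(C)(O)CC1=C(CC(C)(C)O[Si](CC)(CC)CC)C(=O)[C@@]2(C)CCC[C@]2(C)C1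
F5 | step 18 | 3-methyl-4-[(3aS,7aR)-3a,7a-dimethyl-5-{2-methyl-2-[(triethylsilyl)oxy]propyl}-4-oxo-2,3,3a,4,7,7a-hexahydro-1H-inden-6-yl]but-2-enal (E/Z mixture) | O=CC=C(C)CC1=C(CC(C)(C)O[Si](CC)(CC)CC)C(=O)[C@@]2(C)CCC[C@]2(C)C1
F6 | step 11 | (3aS,7aR)-3a,7a-dimethyl-5-(2-methylprop-2-en-1-yl)-2,3,3a,7a-tetrahydro-1H-indene-4,6(5H,7H)-dione | O=C1C(CC(C)=C)C(=O)[C@@]2(C)CCC[C@]2(C)C1
F7 | step 11 | (3aS,7aR)-5-(2-hydroxy-2-methylpropyl)-3a,7a-dimethyl-2,3,3a,7a-tetrahydro-1H-indene-4,6(5H,7H)-dione | O=C1C(CC(C)(C)O)C(=O)[C@@]2(C)CCC[C@]2(C)C1
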